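**Retrosynthetic overview**
- The quinone ring (numbered C1=O, C2–OMe, C3–H, C4=O, C5–CH3, C6–docosyl) comes from phenol 9 by oxidation of the free para position C4. No ring is built: the six-membered carbocycle is carried intact from 2-methoxy-5-methylphenol (1).
- The docosyl chain (C1′–C22′, counted from the ring) is cut at C2′–C3′ and at C6–C1′. An aryl anion at C6, vinyl-Bpin (C1′–C2′) and 1-iodoicosane (C3′–C22′) are joined in one Ni-catalysed conjunctive coupling.
- Enabling feature: ring carbon C6 lies ortho to the C1 oxygen (as OMOM it directs lithiation there) and carries a plain CH2–CH2 spacer. Benzylic C1′ can hold a temporary boron, and C2′ is a primary carbon that bonds to the primary C20 iodide.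
- Order: MOM protection → lithiation/ate complex/conjunctive coupling → C–B to C–H → MOM removal → phenol to p-quinone.

Key step: step 2

Remark: the target has no stereocentre and no stereogenic double bond, so it is achiral and no enantiocontrol is needed; the only stereocentre of the route (in 7) is made racemic and removed in step 3.

**Step 1**
Reactants: 1 2-methoxy-5-methylphenol
Product: 2 1-methoxy-2-(methoxymethoxy)-4-methylbenzene
Conditions: MOMCl (1.5 equiv), i-Pr2NEt (2 equiv), CH2Cl2, 0 °C → rt
Reagents that add atoms: chloromethyl methyl ether (MOMCl), COCCl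
Why: Base-mediated O-alkylation of the only acidic site (phenol) with MOMCl should give the MOM ether, which is the ortho-directing group for step 2 and is inert to organolithium, nickel and fluoride.

**Step 2**
Reactants: 2 1-methoxy-2-(methoxymethoxy)-4-methylbenzene; 3 4,4,5,5-tetramethyl-2-vinyl-1,3,2-dioxaborolane (vinyl-Bpin); 4 1-iodoicosane
Product: 7 rac-2-[1-(3-methoxy-2-(methoxymethoxy)-6-methylphenyl)docosyl]-4,4,5,5-tetramethyl-1,3,2-dioxaborolane, via aryllithium 5 (not isolated), via vinylboron ate complex 6 (not isolated)
Conditions: 2 (1.15 equiv), n-BuLi (1.05 equiv), THF, 0 °C → rt; then 3 (1.05 equiv), –78 → 0 °C; solvent exchange; then 4 (1.0 equiv), NiBr2·glyme (10 mol%), rac-trans-N,N′-dimethylcyclohexane-1,2-diamine (12 mol%), THF/DMSO, rt → 40 °C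
Reagents that add atoms: none
Why: OMOM-directed ortho-lithiation of 2 at the ring carbon between OMOM and CH3 gives 5, which adds to the boron of 3 to give the four-coordinate aryl(vinyl)boronate 6. The diamine–nickel catalyst activates 4 (as an icosyl–nickel species or icosyl radical) and delivers its primary carbon to the terminal CH2 of the electron-rich vinyl group while the aryl group shifts 1,2 from boron to the internal carbon, so the C2′–C3′ bond and the C6–C1′ bond form in one event. The closest known reaction type is the Ni-catalysed conjunctive (three-component) cross-coupling of vinylboron ate complexes with unactivated primary alkyl iodides, a 1,2-boronate rearrangement of the radical-polar-crossover family. No ring is closed, and the single new stereocentre (benzylic C–B) forms as a racemate under the racemic ligand and is deleted in step 3. The step needs lithiation at C6 and not at C3, which the stronger coordination of OMOM compared with OMe should secure, and it needs attack at the vinyl terminus with aryl migration, which is the only carbon group on boron that can shift. It also needs conjunctive coupling to outrun direct aryl–icosyl transfer and β-hydride elimination, for which the diamine–nickel system suited to primary alkyl iodides with β-hydrogens is chosen.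

**Step 3**
Reactants: 7 rac-2-[1-(3-methoxy-2-(methoxymethoxy)-6-methylphenyl)docosyl]-4,4,5,5-tetramethyl-1,3,2-dioxaborolane
Product: 8 2-docosyl-4-methoxy-3-(methoxymethoxy)-1-methylbenzene
Conditions: TBAF·3H2O (3 equiv), toluene, 60 °C
Reagents that add atoms: none
Why: Fluoride-promoted protodeboronation of a secondary benzylic pinacol boronic ester should occur because fluoride adds to boron and the boronate hands its benzylic carbon to a proton of the hydrate water, which erases the racemic stereocentre while OMe, MOM and the chain stay untouched.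

**Step 4**
Reactants: 8 2-docosyl-4-methoxy-3-(methoxymethoxy)-1-methylbenzene
Product: 9 2-docosyl-6-methoxy-3-methylphenol
Conditions: conc. HCl (cat.), MeOH/THF, 50 °C
Reagents that add atoms: none
Why: Acid-catalysed methanolysis of the MOM acetal should free the phenol, since the aryl methyl ether and the saturated chain are stable to HCl/MeOH.

**Step 5**
Reactants: 9 2-docosyl-6-methoxy-3-methylphenol
Product: 10 3-docosyl-5-methoxy-2-methylcyclohexa-2,5-diene-1,4-dione (the target)
Conditions: O2 (1 atm), Co(salen) (10 mol%), DMF/THF, rt
Reagents that add atoms: dioxygen, O=O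
Why: Co(salen)/O2 oxidation of a phenol with a free para position to the 1,4-benzoquinone should work because the cobalt–superoxo species forms the phenoxyl radical and delivers oxygen to C4, while both ortho positions are blocked by docosyl and OMe.

**Compound list**
1 | 2-methoxy-5-methylphenol | COc1ccc(C)cc1O | starting material
2 | 1-methoxy-2-(methoxymethoxy)-4-methylbenzene | COCOc1cc(C)ccc1OC | intermediate
3 | 4,4,5,5-tetramethyl-2-vinyl-1,3,2-dioxaborolane | C=CB1OC(C)(C)C(C)(C)O1 | starting material
4 | 1-iodoicosane | CCCCCCCCCCCCCCCCCCCCI | starting material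
5 | [3-methoxy-2-(methoxymethoxy)-6-methylphenyl]lithium | [Li]c1c(C)ccc(OC)c1OCOC | intermediate
6 | lithium [3-methoxy-2-(methoxymethoxy)-6-methylphenyl](vinyl)(pinacolato)borate | [Li+].C=C[B-]1(OC(C)(C)C(C)(C)O1)c1c(C)ccc(OC)c1OCOC | intermediate
7 | rac-2-[1-(3-methoxy-2-(methoxymethoxy)-6-methylphenyl)docosyl]-4,4,5,5-tetramethyl-1,3,2-dioxaborolane | CCCCCCCCCCCCCCCCCCCCCC(B1OC(C)(C)C(C)(C)O1)c1c(C)ccc(OC)c1OCOC | intermediate
8 | 2-docosyl-4-methoxy-3-(methoxymethoxy)-1-methylbenzene | CCCCCCCCCCCCCCCCCCCCCCc1c(C)ccc(OC)c1OCOC | intermediate
9 | 2-docosyl-6-methoxy-3-methylphenol | CCCCCCCCCCCCCCCCCCCCCCc1c(C)ccc(OC)c1O | intermediate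
10 | 3-docosyl-5-methoxy-2-methylcyclohexa-2,5-diene-1,4-dione | CCCCCCCCCCCCCCCCCCCCCCC1=C(C)C(=O)C=C(OC)C1=O | target

**Summary**
Total step count: 5. Longest linear sequence: 5 steps (1 → 2 → 7 → 8 → 9 → 10).

Steps most likely to fail:

1. Step 2. Metalation may go to the ring position next to OMe instead of the hindered position between OMOM and CH3. The 1,2-shift of the doubly ortho-substituted aryl group may also be slow, so that direct alkyl transfer or β-hydride elimination of the icosyl–nickel species takes over. The fallback sets out from 1 and comes back at 8. Magnesium-mediated ortho-formylation of 1 (MgCl2, Et3N, paraformaldehyde, MeCN, reflux) can only reach the one free ortho position and should give 2-hydroxy-3-methoxy-6-methylbenzaldehyde F1. MOMCl/i-Pr2NEt should then give 3-methoxy-2-(methoxymethoxy)-6-methylbenzaldehyde F2. Wittig methylenation (Ph3PCH3Br, KOt-Bu, THF) should give 2-ethenyl-4-methoxy-3-(methoxymethoxy)-1-methylbenzene F3. Anti-Markovnikov hydroboration with 9-BBN should give 9-{2-[3-methoxy-2-(methoxymethoxy)-6-methylphenyl]ethyl}-9-borabicyclo[3.3.1]nonane F4. Without isolation, F4 is coupled with 1-bromoicosane in an alkyl–alkyl Suzuki reaction (Pd(OAc)2, PCy3, K3PO4·H2O, THF, rt), which forms the same C2′–C3′ bond and gives 8.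

2. Step 3. Protonolysis of the C–B bond may be slow, because the electron-rich, doubly ortho-substituted ring stabilises the developing benzylic negative charge poorly, and adventitious oxidation of the boronate may compete. The fallback sets out from 7 and comes back at 9. Oxidation of the C–B bond (NaBO3·4H2O, THF/H2O, rt) should give 1-[3-methoxy-2-(methoxymethoxy)-6-methylphenyl]docosan-1-ol F5. Ionic hydrogenation (Et3SiH, TFA, CH2Cl2, 0 °C → rt) should then reduce the benzylic alcohol through the oxygen-stabilised benzylic cation. The acid should remove the MOM group in the same operation, the methoxymethyl cation being reduced by the silane, so this sequence lands on 9 and step 4 is not needed.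

3. Step 5. Phenoxyl radicals may couple at the para carbon (diphenoquinone formation), or over-oxidation of the methoxy-bearing ring may occur, before oxygen is delivered to C4. The fallback sets out from 9 and comes back at 10. Para-nitrosation (NaNO2, HCl, EtOH/THF, 0 °C) should give 2-docosyl-6-methoxy-3-methyl-4-nitrosophenol F6. Reduction (Na2S2O4, THF/H2O) should give 4-amino-2-docosyl-6-methoxy-3-methylphenol F7. Oxidation with FeCl3 in aqueous HCl/THF should give 2-docosyl-4-imino-6-methoxy-3-methylcyclohexa-2,5-dien-1-one F8, which should hydrolyse in the acidic medium to 10.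

**Further compounds**
F1 | step 2 | 2-hydroxy-3-methoxy-6-methylbenzaldehyde | COc1ccc(C)c(C=O)c1O
F2 | step 2 | 3-methoxy-2-(methoxymethoxy)-6-methylbenzaldehyde | COCOc1c(OC)ccc(C)c1C=O
F3 | step 2 | 2-ethenyl-4-methoxy-3-(methoxymethoxy)-1-methylbenzene | COCOc1c(OC)ccc(C)c1C=C
F4 | step 2 | 9-{2-[3-methoxy-2-(methoxymethoxy)-6-methylphenyl]ethyl}-9-borabicyclo[3.3.1]nonane | COCOc1c(OC)ccc(C)c1CCB1C2CCCC1CCC2
F5 | step 3 | rac-1-[3-methoxy-2-(methoxymethoxy)-6-methylphenyl]docosan-1-ol | CCCCCCCCCCCCCCCCCCCCCC(O)c1c(C)ccc(OC)c1OCOC
F6 | step 5 | 2-docosyl-6-methoxy-3-methyl-4-nitrosophenol | CCCCCCCCCCCCCCCCCCCCCCc1c(C)c(N=O)cc(OC)c1O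
F7 | step 5 | 4-amino-2-docosyl-6-methoxy-3-methylphenol | CCCCCCCCCCCCCCCCCCCCCCc1c(C)c(N)cc(OC)c1O
F8 | step 5 | 2-docosyl-4-imino-6-methoxy-3-methylcyclohexa-2,5-dien-1-one | CCCCCCCCCCCCCCCCCCCCCCC1=C(C)C(=N)C=C(OC)C1=O
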